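## Retrosynthetic overview

1. Target ⇒ Steglich esterification of the primary alcohol with (Z)-hexadec-11-enoic acid, between two desilylation steps.
2. (Z)-Tetrasubstituted enal ⇒ exocyclic allene by a proposed Pd-catalysed methylboration (then oxidation); allene ⇒ ring ketone by ethynylation and formate hydrogenolysis.
3. Side-chain carbinol ⇒ CBS reduction of a skipped dienone ⇒ α-selective geranylbarium addition to an (E)-enal ⇒ Wittig ⇒ hydroboration of an allyl group.
4. Ring stereotriad ⇒ MeLi addition to a ketone, and Cu-catalysed asymmetric conjugate addition with anti allylation on a 2-methyl enone monoketal.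
5. Rings: no ring is built; the single cyclohexane ring is carried from purchased enone 1, and its dioxolane protecting ring is removed in step 13.

Assumption: 1, 4, 13, 15 and 29 are purchased; the Josiphos enantiomer in step 3 is the one that gives the 6S adduct (to be confirmed on first run); TBS = tert-butyldimethylsilyl, TES = triethylsilyl, TIPS = triisopropylsilyl; ring locants in the Why lines follow the target name (C1 = CH with the three-carbon arm, C2 = quaternary C, C3 = carbinol C, C5 = ring CH2 next to ylidene carbon C6).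

## Route

Step 1
Reactants: 1 1,4-dioxaspiro[4.5]dec-6-en-8-one
Product: 2 7-iodo-1,4-dioxaspiro[4.5]dec-6-en-8-one
Conditions: I2, pyridine, CH2Cl2, 0 °C → rt
Reagents that add atoms: iodine (II)
Why: Johnson α-iodination (pyridine conjugate addition, enolate iodination, elimination; a Baylis–Hillman-type sequence) gives only the α-iodoenone.

Step 2
Reactants: 2 7-iodo-1,4-dioxaspiro[4.5]dec-6-en-8-one
Product: 3 7-methyl-1,4-dioxaspiro[4.5]dec-6-en-8-one
Conditions: Me4Sn, Pd2(dba)3 (2.5 mol %), AsPh3, CuI (10 mol %), NMP, 60 °C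
Reagents that add atoms: tetramethylstannane (C[Sn](C)(C)C)
Why: Stille coupling of the electron-poor vinyl iodide transfers methyl regiospecifically and leaves enone and ketal intact.

Step 3
Reactants: 3 7-methyl-1,4-dioxaspiro[4.5]dec-6-en-8-one; 4 (3-bromopropoxy)(tert-butyl)dimethylsilane
Product: 7 (6S,7S)-7-allyl-6-[3-(TBS-oxy)propyl]-7-methyl-1,4-dioxaspiro[4.5]decan-8-one, via Grignard reagent 5 (not isolated), via magnesium enolate 6 (not isolated)
Conditions: 4, Mg, Et2O; then 3, CuBr·SMe2 (5 mol %), Josiphos [1-[2-(diphenylphosphino)ferrocenyl]ethyldicyclohexylphosphine] (6 mol %, enantiomer chosen for the 6S adduct), t-BuOMe, −75 °C; then allyl iodide, DMPU, −75 → 0 °C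
Reagents that add atoms: magnesium ([Mg]); allyl iodide (C=CCI)
Why: Copper-catalysed asymmetric conjugate addition of the Grignard reagent sets the ring CH centre (6S, ligand control), and the magnesium enolate is allylated anti to the new neighbouring chain (trans vicinal dialkylation), setting the quaternary centre (7S).

Step 4
Reactants: 7 (6S,7S)-7-allyl-6-[3-(TBS-oxy)propyl]-7-methyl-1,4-dioxaspiro[4.5]decan-8-one
Product: 8 (6S,7S,8S)-7-allyl-6-[3-(TBS-oxy)propyl]-7,8-dimethyl-1,4-dioxaspiro[4.5]decan-8-ol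
Conditions: MeLi, Et2O, −78 → −30 °C
Reagents that add atoms: methyllithium ([Li]C)
Why: 1,2-Addition by axial attack on the chair with both carbon chains equatorial and the C7 methyl axial (which blocks the equatorial approach) gives the 8S carbinol with OH cis to the C7 methyl.

Step 5
Reactants: 8 (6S,7S,8S)-7-allyl-6-[3-(TBS-oxy)propyl]-7,8-dimethyl-1,4-dioxaspiro[4.5]decan-8-ol
Product: 9 (6S,7S,8S)-7-allyl-6-[3-(TBS-oxy)propyl]-7,8-dimethyl-8-(TES-oxy)-1,4-dioxaspiro[4.5]decane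
Conditions: Et3SiOTf, 2,6-lutidine, CH2Cl2, −78 → 0 °C
Reagents that add atoms: triethylsilyl trifluoromethanesulfonate (CC[Si](CC)(CC)OS(=O)(=O)C(F)(F)F)
Why: Silyl triflate silylation caps the hindered tertiary alcohol so it cannot form lactols, add to enals or be acylated later; the ketal tolerates these cold conditions.

Step 6
Reactants: 9 (6S,7S,8S)-7-allyl-6-[3-(TBS-oxy)propyl]-7,8-dimethyl-8-(TES-oxy)-1,4-dioxaspiro[4.5]decane
Product: 11 3-[(6S,7S,8S)-6-[3-(TBS-oxy)propyl]-7,8-dimethyl-8-(TES-oxy)-1,4-dioxaspiro[4.5]decan-7-yl]propan-1-ol, via alkylborane 10 (not isolated)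
Conditions: 9-BBN (9-borabicyclo[3.3.1]nonane), THF, 0 °C → rt; then NaOH (aq), H2O2, 0 °C → rt
Reagents that add atoms: 9-borabicyclo[3.3.1]nonane (B1C2CCCC1CCC2); hydrogen peroxide (OO)
Why: Brown hydroboration–oxidation adds anti-Markovnikov to the only alkene and gives the primary alcohol.

Step 7
Reactants: 11 3-[(6S,7S,8S)-6-[3-(TBS-oxy)propyl]-7,8-dimethyl-8-(TES-oxy)-1,4-dioxaspiro[4.5]decan-7-yl]propan-1-ol
Product: 12 3-[(6S,7S,8S)-6-[3-(TBS-oxy)propyl]-7,8-dimethyl-8-(TES-oxy)-1,4-dioxaspiro[4.5]decan-7-yl]propanal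
Conditions: TEMPO (2,2,6,6-tetramethylpiperidin-1-oxyl, 10 mol %), PhI(OAc)2, CH2Cl2, rt
Reagents that add atoms: none
Why: TEMPO/PhI(OAc)2 oxidation stops at the aldehyde and spares silyl ethers and ketal.

Step 8
Reactants: 12 3-[(6S,7S,8S)-6-[3-(TBS-oxy)propyl]-7,8-dimethyl-8-(TES-oxy)-1,4-dioxaspiro[4.5]decan-7-yl]propanal; 13 2-(triphenylphosphoranylidene)propanal
Product: 14 (2E)-2-methyl-5-[(6S,7S,8S)-6-[3-(TBS-oxy)propyl]-7,8-dimethyl-8-(TES-oxy)-1,4-dioxaspiro[4.5]decan-7-yl]pent-2-enal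
Conditions: toluene, 90 °C
Reagents that add atoms: none
Why: Wittig olefination with the stabilised α-methyl ylide gives the (E)-2-methyl enal.

Step 9
Reactants: 14 (2E)-2-methyl-5-[(6S,7S,8S)-6-[3-(TBS-oxy)propyl]-7,8-dimethyl-8-(TES-oxy)-1,4-dioxaspiro[4.5]decan-7-yl]pent-2-enal; 15 geranyl chloride [(2E)-1-chloro-3,7-dimethylocta-2,6-diene]
Product: 17 (3E,7E)-4,8,12-trimethyl-1-[(6S,7S,8S)-6-[3-(TBS-oxy)propyl]-7,8-dimethyl-8-(TES-oxy)-1,4-dioxaspiro[4.5]decan-7-yl]trideca-3,7,11-trien-5-ol (both C5 epimers), via geranylbarium chloride 16 (not isolated)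
Conditions: BaI2, lithium biphenylide, THF, rt; then 15, −78 °C; then 14, −78 °C
Reagents that add atoms: barium diiodide ([Ba+2].[I-].[I-])
Why: Allylbarium carbonyl addition occurs at the α-carbon with retention of the E double bond, giving the linear bis-allylic alcohol; its carbinol configuration is erased in step 10.

Step 10
Reactants: 17 (3E,7E)-4,8,12-trimethyl-1-[(6S,7S,8S)-6-[3-(TBS-oxy)propyl]-7,8-dimethyl-8-(TES-oxy)-1,4-dioxaspiro[4.5]decan-7-yl]trideca-3,7,11-trien-5-ol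
Product: 18 (3E,7E)-4,8,12-trimethyl-1-[(6S,7S,8S)-6-[3-(TBS-oxy)propyl]-7,8-dimethyl-8-(TES-oxy)-1,4-dioxaspiro[4.5]decan-7-yl]trideca-3,7,11-trien-5-one
Conditions: Dess–Martin periodinane, CH2Cl2, 0 °C
Reagents that add atoms: none
Why: Dess–Martin oxidation under cold, near-neutral conditions gives the skipped dienone without moving the β,γ-double bond into conjugation.

Step 11
Reactants: 18 (3E,7E)-4,8,12-trimethyl-1-[(6S,7S,8S)-6-[3-(TBS-oxy)propyl]-7,8-dimethyl-8-(TES-oxy)-1,4-dioxaspiro[4.5]decan-7-yl]trideca-3,7,11-trien-5-one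
Product: 19 (3E,5R,7E)-4,8,12-trimethyl-1-[(6S,7S,8S)-6-[3-(TBS-oxy)propyl]-7,8-dimethyl-8-(TES-oxy)-1,4-dioxaspiro[4.5]decan-7-yl]trideca-3,7,11-trien-5-ol
Conditions: (S)-1-methyl-3,3-diphenyltetrahydro-1H,3H-pyrrolo[1,2-c][1,3,2]oxazaborole (0.3 equiv), catecholborane, toluene, −78 °C
Reagents that add atoms: none
Why: Corey–Bakshi–Shibata reduction, with the α-methylalkenyl group as the large substituent, delivers hydride in the same sense as acetophenone → (R)-1-phenylethanol and sets the 5R carbinol.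

Step 12
Reactants: 19 (3E,5R,7E)-4,8,12-trimethyl-1-[(6S,7S,8S)-6-[3-(TBS-oxy)propyl]-7,8-dimethyl-8-(TES-oxy)-1,4-dioxaspiro[4.5]decan-7-yl]trideca-3,7,11-trien-5-ol
Product: 20 5-O-triisopropylsilyl ether of 19 (all stereocentres unchanged)
Conditions: i-Pr3SiOTf, 2,6-lutidine, CH2Cl2, −78 → 0 °C
Reagents that add atoms: triisopropylsilyl trifluoromethanesulfonate (CC(C)[Si](C(C)C)(C(C)C)OS(=O)(=O)C(F)(F)F)
Why: Silyl triflate silylation gives a robust secondary TIPS ether that outlasts the later removal of the TBS and TES groups.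

Step 13
Reactants: 20 5-O-triisopropylsilyl ether of 19
Product: 21 (2S,3S,4S)-2-[3-(TBS-oxy)propyl]-3,4-dimethyl-4-(TES-oxy)-3-[(3E,5R,7E)-4,8,12-trimethyl-5-(TIPS-oxy)trideca-3,7,11-trien-1-yl]cyclohexan-1-one
Conditions: In(OTf)3 (5 mol %), acetone/H2O (20:1), rt
Reagents that add atoms: water (O)
Why: Lewis-acid-catalysed ketal hydrolysis frees the ring ketone while the silyl ethers survive; the α-stereocentre is already the thermodynamically preferred epimer (both chains equatorial), so it is not eroded.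

Step 14
Reactants: 21 (2S,3S,4S)-2-[3-(TBS-oxy)propyl]-3,4-dimethyl-4-(TES-oxy)-3-[(3E,5R,7E)-4,8,12-trimethyl-5-(TIPS-oxy)trideca-3,7,11-trien-1-yl]cyclohexan-1-one
Product: 23 methyl carbonate of the 1-ethynylcyclohexan-1-ol derived from 21 (either configuration at the new carbinol carbon), via magnesium alkoxide 22 (not isolated)
Conditions: HC≡CMgBr, THF, 0 °C → rt; then ClCO2Me, −78 → 0 °C
Reagents that add atoms: ethynylmagnesium bromide (C#C[Mg]Br); methyl chloroformate (COC(=O)Cl)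
Why: Grignard 1,2-addition of the small ethynyl nucleophile and in-flask O-acylation give the propargylic carbonate; the new carbinol centre is destroyed in step 15.

Step 15
Reactants: 23 methyl carbonate of the 1-ethynylcyclohexan-1-ol derived from 21
Product: 24 tert-butyl{3-[(1R,2S,3S)-6-ethenylidene-2,3-dimethyl-3-(TES-oxy)-2-[(3E,5R,7E)-4,8,12-trimethyl-5-(TIPS-oxy)trideca-3,7,11-trien-1-yl]cyclohexyl]propoxy}dimethylsilane (exocyclic allene)
Conditions: Pd2(dba)3·CHCl3 (2.5 mol %), PBu3 (10 mol %), HCO2NH4, THF, 40 °C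
Reagents that add atoms: none
Why: Tsuji formate hydrogenolysis: zerovalent palladium ionises the propargylic carbonate in an SN2' sense to an allenylpalladium, formate supplies hydride, and reductive elimination gives the 1,1-disubstituted allene.

Step 16
Reactants: 24 exocyclic allene
Product: 26 (2Z)-2-[(2R,3S,4S)-2-[3-(TBS-oxy)propyl]-3,4-dimethyl-4-(TES-oxy)-3-[(3E,5R,7E)-4,8,12-trimethyl-5-(TIPS-oxy)trideca-3,7,11-trien-1-yl]cyclohexylidene]propan-1-ol, via allylboronate 25 (not isolated)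
Conditions: Pd(dba)2 (5 mol %), MeI, B2pin2, toluene, 60 °C; then NaOH (aq), H2O2, THF, 0 °C
Reagents that add atoms: iodomethane (CI); bis(pinacolato)diboron (CC1(C)OB(OC1(C)C)B1OC(C)(C)C(C)(C)O1); hydrogen peroxide (OO)
Why: Proposed new method: Pd-catalysed three-component methylboration of a 1,1-disubstituted exocyclic allene – MeI adds oxidatively to zerovalent palladium, Me–Pd–I binds the terminal C=C in the ring plane from the open C5-methylene side (the C1 side is screened by the C1 arm and the quaternary C2), methyl migrates to the central allene carbon to give the π-allyl complex with C1 anti, and B2pin2 transmetalation with C–B reductive elimination at the CH2 terminus outruns syn/anti exchange (which would need a tertiary σ-palladium), so CH3 ends cis to C5 and CH2B (CH2OH after stereoretentive oxidation) cis to C1, i.e. the Z tetrasubstituted alkene; the closest known reaction type is the Pd-catalysed acylboration (carbopalladation/π-allyl borylation) of allenes with an organic halide and B2pin2.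

Step 17
Reactants: 26 (Z)-allylic alcohol
Product: 27 (2Z)-2-[(2R,3S,4S)-2-[3-(TBS-oxy)propyl]-3,4-dimethyl-4-(TES-oxy)-3-[(3E,5R,7E)-4,8,12-trimethyl-5-(TIPS-oxy)trideca-3,7,11-trien-1-yl]cyclohexylidene]propanal
Conditions: TEMPO (2,2,6,6-tetramethylpiperidin-1-oxyl, 10 mol %), PhI(OAc)2, CH2Cl2, rt
Reagents that add atoms: none
Why: TEMPO/PhI(OAc)2 oxidation of the primary allylic alcohol is non-isomerising, so the Z enal geometry is kept.

Step 18
Reactants: 27 tris-silylated (Z)-enal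
Product: 28 (2Z)-2-[(2R,3S,4S)-4-hydroxy-2-(3-hydroxypropyl)-3,4-dimethyl-3-[(3E,5R,7E)-4,8,12-trimethyl-5-(TIPS-oxy)trideca-3,7,11-trien-1-yl]cyclohexylidene]propanal
Conditions: HF·pyridine, pyridine, THF, 0 °C → rt
Reagents that add atoms: none
Why: Rate-selective desilylation: buffered HF·pyridine removes the primary TBS and tertiary TES ethers while the bulkier secondary TIPS ether stays.

Step 19
Reactants: 28 diol enal; 29 (11Z)-hexadec-11-enoic acid
Product: 30 3-[(1R,2S,3S,6Z)-3-hydroxy-2,3-dimethyl-6-(1-oxopropan-2-ylidene)-2-[(3E,5R,7E)-4,8,12-trimethyl-5-(TIPS-oxy)trideca-3,7,11-trien-1-yl]cyclohexyl]propyl (11Z)-hexadec-11-enoate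
Conditions: DCC (N,N'-dicyclohexylcarbodiimide), DMAP (4-dimethylaminopyridine, 10 mol %), CH2Cl2, 0 °C → rt
Reagents that add atoms: none
Why: Steglich esterification acylates only the primary alcohol, since the tertiary alcohol is inert and the secondary one is still silylated.

Step 20
Reactants: 30 TIPS-protected ester
Product: 31 3-[(1R,2S,3S,6Z)-3-hydroxy-2-[(3E,5R,7E)-5-hydroxy-4,8,12-trimethyltrideca-3,7,11-trien-1-yl]-2,3-dimethyl-6-(1-oxopropan-2-ylidene)cyclohexyl]propyl (11Z)-hexadec-11-enoate (CNP0177216.2)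
Conditions: TBAF (tetrabutylammonium fluoride), AcOH (1:1), THF, 0 °C → rt
Reagents that add atoms: none
Why: Fluoride desilylation buffered with acetic acid removes the TIPS group without cleaving the ester or isomerising the enal, giving the target.

## Compound list

1 | 1,4-dioxaspiro[4.5]dec-6-en-8-one | O=C1C=CC2(CC1)OCCO2 | starting material
2 | 7-iodo-1,4-dioxaspiro[4.5]dec-6-en-8-one | O=C1C(I)=CC2(CC1)OCCO2 | intermediate
3 | 7-methyl-1,4-dioxaspiro[4.5]dec-6-en-8-one | O=C1C(C)=CC2(CC1)OCCO2 | intermediate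
4 | (3-bromopropoxy)(tert-butyl)dimethylsilane | CC(C)(C)[Si](C)(C)OCCCBr | starting material
5 | [3-(TBS-oxy)propyl]magnesium bromide | CC(C)(C)[Si](C)(C)OCCC[Mg]Br | intermediate
6 | bromomagnesium enolate of the (6S) conjugate adduct | CC(C)(C)[Si](C)(C)OCCC[C@@H]1C2(OCCO2)CCC(O[Mg]Br)=C1C | intermediate
7 | (6S,7S)-7-allyl-6-[3-(TBS-oxy)propyl]-7-methyl-1,4-dioxaspiro[4.5]decan-8-one | CC(C)(C)[Si](C)(C)OCCC[C@@H]1C2(OCCO2)CCC(=O)[C@@]1(C)CC=C | intermediate
8 | (6S,7S,8S)-7-allyl-6-[3-(TBS-oxy)propyl]-7,8-dimethyl-1,4-dioxaspiro[4.5]decan-8-ol | CC(C)(C)[Si](C)(C)OCCC[C@@H]1C2(OCCO2)CC[C@](C)(O)[C@@]1(C)CC=C | intermediate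
9 | 8-O-triethylsilyl ether of 8 | CC(C)(C)[Si](C)(C)OCCC[C@@H]1C2(OCCO2)CC[C@](C)(O[Si](CC)(CC)CC)[C@@]1(C)CC=C | intermediate
10 | B-alkyl-9-borabicyclo[3.3.1]nonane from 9 (boron on the terminal carbon of the former allyl group) | CC(C)(C)[Si](C)(C)OCCC[C@@H]1C2(OCCO2)CC[C@](C)(O[Si](CC)(CC)CC)[C@@]1(C)CCCB3C4CCCC3CCC4 | intermediate
11 | 3-[(6S,7S,8S)-6-[3-(TBS-oxy)propyl]-7,8-dimethyl-8-(TES-oxy)-1,4-dioxaspiro[4.5]decan-7-yl]propan-1-ol | CC(C)(C)[Si](C)(C)OCCC[C@@H]1C2(OCCO2)CC[C@](C)(O[Si](CC)(CC)CC)[C@@]1(C)CCCO | intermediate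
12 | corresponding propanal | CC(C)(C)[Si](C)(C)OCCC[C@@H]1C2(OCCO2)CC[C@](C)(O[Si](CC)(CC)CC)[C@@]1(C)CCC=O | intermediate
13 | 2-(triphenylphosphoranylidene)propanal | CC(C=O)=P(c1ccccc1)(c1ccccc1)c1ccccc1 | starting material
14 | (2E)-2-methylpent-2-enal carrying the spiroketal ring at C5 | CC(C)(C)[Si](C)(C)OCCC[C@@H]1C2(OCCO2)CC[C@](C)(O[Si](CC)(CC)CC)[C@@]1(C)CC/C=C(\C)C=O | intermediate
15 | geranyl chloride, (2E)-1-chloro-3,7-dimethylocta-2,6-diene | ClC/C=C(\C)CCC=C(C)C | starting material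
16 | geranylbarium chloride | Cl[Ba]C/C=C(\C)CCC=C(C)C | intermediate
17 | (3E,7E)-trienol, both epimers at the side-chain carbinol | CC(C)(C)[Si](C)(C)OCCC[C@@H]1C2(OCCO2)CC[C@](C)(O[Si](CC)(CC)CC)[C@@]1(C)CC/C=C(\C)C(O)C/C=C(\C)CCC=C(C)C | intermediate
18 | (3E,7E)-trien-5-one (skipped dienone) | CC(C)(C)[Si](C)(C)OCCC[C@@H]1C2(OCCO2)CC[C@](C)(O[Si](CC)(CC)CC)[C@@]1(C)CC/C=C(\C)C(=O)C/C=C(\C)CCC=C(C)C | intermediate
19 | (3E,5R,7E)-trien-5-ol | CC(C)(C)[Si](C)(C)OCCC[C@@H]1C2(OCCO2)CC[C@](C)(O[Si](CC)(CC)CC)[C@@]1(C)CC/C=C(\C)[C@H](O)C/C=C(\C)CCC=C(C)C | intermediate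
20 | 5-O-triisopropylsilyl ether of 19 | CC(C)(C)[Si](C)(C)OCCC[C@@H]1C2(OCCO2)CC[C@](C)(O[Si](CC)(CC)CC)[C@@]1(C)CC/C=C(\C)[C@H](O[Si](C(C)C)(C(C)C)C(C)C)C/C=C(\C)CCC=C(C)C | intermediate
21 | (2S,3S,4S)-2-[3-(TBS-oxy)propyl]-3,4-dimethyl-4-(TES-oxy)-3-[(3E,5R,7E)-4,8,12-trimethyl-5-(TIPS-oxy)trideca-3,7,11-trien-1-yl]cyclohexan-1-one | CC(C)(C)[Si](C)(C)OCCC[C@@H]1C(=O)CC[C@](C)(O[Si](CC)(CC)CC)[C@@]1(C)CC/C=C(\C)[C@H](O[Si](C(C)C)(C(C)C)C(C)C)C/C=C(\C)CCC=C(C)C | intermediate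
22 | bromomagnesium alkoxide of the 1-ethynyl carbinol from 21 | CC(C)(C)[Si](C)(C)OCCC[C@@H]1C(C#C)(O[Mg]Br)CC[C@](C)(O[Si](CC)(CC)CC)[C@@]1(C)CC/C=C(\C)[C@H](O[Si](C(C)C)(C(C)C)C(C)C)C/C=C(\C)CCC=C(C)C | intermediate
23 | methyl carbonate of the 1-ethynyl carbinol from 21 (carbinol carbon unassigned) | CC(C)(C)[Si](C)(C)OCCC[C@@H]1C(C#C)(OC(=O)OC)CC[C@](C)(O[Si](CC)(CC)CC)[C@@]1(C)CC/C=C(\C)[C@H](O[Si](C(C)C)(C(C)C)C(C)C)C/C=C(\C)CCC=C(C)C | intermediate
24 | exocyclic allene, (1R,2S,3S)-6-ethenylidenecyclohexane | CC(C)(C)[Si](C)(C)OCCC[C@@H]1C(=C=C)CC[C@](C)(O[Si](CC)(CC)CC)[C@@]1(C)CC/C=C(\C)[C@H](O[Si](C(C)C)(C(C)C)C(C)C)C/C=C(\C)CCC=C(C)C | intermediate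
25 | pinacol (2Z)-2-(cyclohexylidene)propylboronate, CH2B cis to C1 | CC(C)(C)[Si](C)(C)OCCC[C@@H]1/C(=C(/C)CB2OC(C)(C)C(C)(C)O2)CC[C@](C)(O[Si](CC)(CC)CC)[C@@]1(C)CC/C=C(\C)[C@H](O[Si](C(C)C)(C(C)C)C(C)C)C/C=C(\C)CCC=C(C)C | intermediate
26 | (2Z)-2-(cyclohexylidene)propan-1-ol, CH2OH cis to C1 | CC(C)(C)[Si](C)(C)OCCC[C@@H]1/C(=C(/C)CO)CC[C@](C)(O[Si](CC)(CC)CC)[C@@]1(C)CC/C=C(\C)[C@H](O[Si](C(C)C)(C(C)C)C(C)C)C/C=C(\C)CCC=C(C)C | intermediate
27 | tris-silylated (2Z)-2-(cyclohexylidene)propanal | CC(C)(C)[Si](C)(C)OCCC[C@@H]1/C(=C(/C)C=O)CC[C@](C)(O[Si](CC)(CC)CC)[C@@]1(C)CC/C=C(\C)[C@H](O[Si](C(C)C)(C(C)C)C(C)C)C/C=C(\C)CCC=C(C)C | intermediate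
28 | (Z)-enal with free primary and tertiary OH, side-chain O-TIPS | OCCC[C@@H]1/C(=C(/C)C=O)CC[C@](C)(O)[C@@]1(C)CC/C=C(\C)[C@H](O[Si](C(C)C)(C(C)C)C(C)C)C/C=C(\C)CCC=C(C)C | intermediate
29 | (11Z)-hexadec-11-enoic acid | CCCC/C=C\CCCCCCCCCC(=O)O | starting material
30 | side-chain O-TIPS ether of the target | CCCC/C=C\CCCCCCCCCC(=O)OCCC[C@@H]1/C(=C(/C)C=O)CC[C@](C)(O)[C@@]1(C)CC/C=C(\C)[C@H](O[Si](C(C)C)(C(C)C)C(C)C)C/C=C(\C)CCC=C(C)C | intermediate
31 | 3-[(1R,2S,3S,6Z)-3-hydroxy-2-[(3E,5R,7E)-5-hydroxy-4,8,12-trimethyltrideca-3,7,11-trien-1-yl]-2,3-dimethyl-6-(1-oxopropan-2-ylidene)cyclohexyl]propyl (11Z)-hexadec-11-enoate | CCCC/C=C\CCCCCCCCCC(=O)OCCC[C@@H]1/C(=C(/C)C=O)CC[C@](C)(O)[C@@]1(C)CC/C=C(\C)[C@H](O)C/C=C(\C)CCC=C(C)C | target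

## Step count and risks

Total step count: 20. Longest linear sequence: 20 steps (1 → 31); 4, 13, 15 and 29 are purchased.

The three steps most likely to fail:

**Step 16 (proposed new methylboration).** Risks are β-hydride loss from the π-allyl intermediate, slow methyl insertion, and syn/anti leakage that would erode the Z geometry. The fallback uses known chemistry, sets out from ketone 21 and returns at enal 27. Ketone 21 is treated with 2-propenylmagnesium bromide and CeCl3 (THF, −78 °C) to give the tertiary 1-(prop-1-en-2-yl)cyclohexan-1-ol F7. Oxidative 1,3-transposition with pyridinium chlorochromate, C5H5NH[CrO3Cl] (CH2Cl2, rt; Babler–Dauben oxidation), converts F7 directly into the α-methyl enal. This comes as an E/Z mixture with no reliable bias; the Z isomer 27 is separated on AgNO3-impregnated silica and the E isomer is recycled by photochemical or iodine-catalysed equilibration.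

**Step 3 (asymmetric conjugate addition with allylation on a γ-ketal, α-methyl enone).** Risks are low reactivity of the trisubstituted enone and insufficient enantioselectivity. The fallback sets out from Grignard reagent 5 and returns at 7. Reagent 5 is transmetalated with ZnCl2 (0.5 equiv; magnesium salts removed with 1,4-dioxane) to bis[3-(TBS-oxy)propyl]zinc F1. F1 is added under Cu(OTf)2 and (R,S,S)-O,O'-(1,1'-binaphthalene-2,2'-diyl)-N,N-bis(1-phenylethyl)phosphoramidite catalysis to the purchased symmetrical quinone monoketal 1,4-dioxaspiro[4.5]deca-6,9-dien-8-one F2; this desymmetrising dialkylzinc conjugate addition is established chemistry and gives (6S)-6-[3-(TBS-oxy)propyl]-1,4-dioxaspiro[4.5]dec-9-en-8-one F3. The enone can be enolised only on its saturated side, so LiN(iPr)2/MeI gives the (6S,7S)-7-methyl enone F4, and a second LiN(iPr)2/allyl iodide alkylation (allyl anti to the neighbouring chain) gives the (6S,7S)-7-allyl-7-methyl enone F5. Chemoselective 1,4-reduction of the remaining enone with [(Ph3P)CuH]6 leaves the allyl group alone and delivers 7.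

**Step 4 (facial selectivity of methyl addition next to the quaternary centre).** The fallback sets out from ketone 7 and returns at alcohol 8. Corey–Chaykovsky reaction of 7 with dimethylsulfonium methylide (Me3S+ I−, n-BuLi, THF, −10 °C) delivers CH2 irreversibly along the axial trajectory and gives the spiro-epoxide of 7 F6, with the oxirane oxygen cis to the C7 methyl. Regioselective hydride opening at the oxirane CH2 with LiBHEt3 (THF, 0 °C) then gives 8.

Further compounds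
F1 | step 3 | bis[3-(tert-butyldimethylsilyloxy)propyl]zinc | CC(C)(C)[Si](C)(C)OCCC[Zn]CCCO[Si](C)(C)C(C)(C)C
F2 | step 3 | 1,4-dioxaspiro[4.5]deca-6,9-dien-8-one | O=C1C=CC2(C=C1)OCCO2
F3 | step 3 | (6S)-6-[3-(tert-butyldimethylsilyloxy)propyl]-1,4-dioxaspiro[4.5]dec-9-en-8-one | CC(C)(C)[Si](C)(C)OCCC[C@@H]1C2(OCCO2)C=CC(=O)C1
F4 | step 3 | (6S,7S)-6-[3-(tert-butyldimethylsilyloxy)propyl]-7-methyl-1,4-dioxaspiro[4.5]dec-9-en-8-one | CC(C)(C)[Si](C)(C)OCCC[C@@H]1C2(OCCO2)C=CC(=O)[C@H]1C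
F5 | step 3 | (6S,7S)-7-allyl-6-[3-(tert-butyldimethylsilyloxy)propyl]-7-methyl-1,4-dioxaspiro[4.5]dec-9-en-8-one | CC(C)(C)[Si](C)(C)OCCC[C@@H]1C2(OCCO2)C=CC(=O)[C@@]1(C)CC=C
F6 | step 4 | spiro-epoxide of 7 (oxirane O cis to the C7 methyl, oxirane CH2 on the allyl face) | CC(C)(C)[Si](C)(C)OCCC[C@@H]1C2(OCCO2)CC[C@]3(OC3)[C@@]1(C)CC=C
F7 | step 16 | tertiary 1-(prop-1-en-2-yl)cyclohexan-1-ol from 21 | CC(C)(C)[Si](C)(C)OCCC[C@@H]1C(O)(C(C)=C)CC[C@](C)(O[Si](CC)(CC)CC)[C@@]1(C)CC/C=C(\C)[C@H](O[Si](C(C)C)(C(C)C)C(C)C)C/C=C(\C)CCC=C(C)C
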